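Through a run in which each substrate reacts in proportion to its own amount I hold one ratio fixed: both mirror-image substrates meet the same free catalyst and the same reagent at every moment, so the logarithm of the fraction left of the left-handed substrate keeps a constant ratio to that of the right-handed substrate (the selectivity factor), however the catalyst fares.

| setting | ash | birch | beta | zeta |
|---|---|---|---|---|
| left-handed substrate | 0.41 M | 0.41 M | 0.41 M | 0.41 M |
| right-handed substrate | 0.41 M | 0.41 M | 0.41 M | 0.41 M |
| reagent | 1 equiv | 1 equiv | 1.00 equiv | 1.00 equiv |
| free catalyst | 0.6 mol% | 2.3 mol% | 0.5 mol% | 1.5 mol% |
| remark | run made earlier | run made earlier |  |  |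
| time |  |  | 12 min | 12 min |

- ash (time / min: right-handed substrate / %, left-handed substrate / %): 1.00: 51, 50; 3.00: 49, 44; 5.00: 46, 44; 8.00: 45, 42
- birch (time / min: right-handed substrate / %, left-handed substrate / %): 1.00: 48, 42; 3.00: 40, 34; 5.00: 39, 33; 8.00: 38, 30

(standard deviation of a reading: 1.5 percentage points)

- free catalyst is single-handed; left-handed substrate and right-handed substrate are mirror images of each other, charged as a racemate, each of them at the stated concentration
- an excess is the difference of the two amounts in percent of their sum
- an excess is below zero if the other one leads

- which of the two ends with the higher excess of right-handed substrate over left-handed substrate among what is left of the two ("neither" if they lie within 2 percentage points) (beta / zeta / neither)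
- excess of right-handed substrate over left-handed substrate among what is left of the two at the end, beta
- excess of right-handed substrate over left-handed substrate among what is left of the two at the end, zeta

The birch run at 8.00 min reads that factor as 1.86, so I take the excess as 0.301 (the factor less one, over the factor plus one) times the negative logarithm of the fraction of the pair left.

How far each flask gets remains to be found. The ash run stands at 43.3 by 8.00 min. That count, the fraction of the pair gone, times 2, over the loading on the left-handed substrate, is the turnovers per catalyst charged. As a reading it carries the scatter. Birch starts at 8.70 by 1.00 min. By 3.00 min the two runs lie together, ash at 23.3 and birch at 22.6. Then birch bends and reaches 27.8 by 8.00 min.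

I give beta the ash count, which means 10.8% of the pair gone and an excess of 3.45%. For zeta I draw a straight line in loading between the two runs, which gives 35.1 turnovers, 26.3% gone and an excess of 9.20%. Both leave out the creep from the last reading to 12 min.

The forecast, which sees that “Each run therefore heads for a plateau set by catalyst loading, not by time.”, gives 3.8% for beta and 8.8% for zeta, and names zeta. My beta lies lower and my zeta higher.

The flasks give 5.87% for beta and 13.7% for zeta, so zeta leads, as the forecast said, and both of its values lie within tolerance.

    reagent + free catalyst + right-handed substrate → free catalyst + right-handed product (k = 17.0 M⁻² min⁻¹)
    free catalyst → spent catalyst A (k = 0.0830 min⁻¹)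
    reagent + free catalyst + left-handed substrate → free catalyst + left-handed product (k = 40.0 M⁻² min⁻¹)
    reagent + free catalyst → spent catalyst B (k = 0.0370 M⁻¹ min⁻¹)

The gap between the flasks comes from the loading: zeta run at beta's loading ends at 5.87% instead of 13.7%. Counted at 12 min, beta made 53.6 turnovers per catalyst against my 43.3, and zeta 37.7 against my 35.1. For the neighbour, beta charged with 1.2 mol% of free catalyst, the same line gives 37.9 turnovers and 22.7% of the pair gone, and that flask shows 24.8% gone with an excess of 11.8%.

The runs are calculated from invented constants; scatter was added.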